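**Retrosynthetic overview**
1. Target 27 is cut first at the amide bond. This gives (R)-2-hydroxypentacosanoic acid 25 (fragment 3, from methyl (R)-glycidate and a docosyl Grignard reagent) and the protected D-ribo amine 20. The C2–N bond of 20 comes from a C2–OH by triflate/azide inversion.
2. The key disconnection is C5–C6 (sphingoid numbering): the C5 methylene next to the C4 carbinol, and the alkenyl CH. Fragment 1 is the N-phthalimidoyl 2-deoxy-D-galactopyranoside 4 and fragment 2 is the (E)-alkenyl bromide 13. One nickel/photoredox operation cleaves the sugar C1–C2 bond and couples the released radical.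
3. Enabling feature: chain atoms C5H2–C4H(O)–C3H(O)–C2H(O)–C1H2O are sugar atoms C2–C6 of 2-deoxy-D-lyxo-hexopyranose. In its tetrahydropyran ring (O5, C1–C5) the oxygen-free C2 sits next to the acetal carbon C1. An O-centred radical on C1 therefore expels C2 as a primary radical and leaves C1 as a formate on O5, the one oxygen that must become nitrogen.
4. Rings: the trans-cyclopropane, the only ring of 27, is formed first (step 4). The pyran ring is bought with D-galactal, and a temporary cis-fused dioxolane is closed on O3/O4 in step 2. The pyran ring is opened in step 9 and the dioxolane is removed in step 16.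

Key step: step 9

Remark: chain atoms carry sphingoid numbering (C1 = CH2O, C2 = C–N) and sugar atoms carry carbohydrate numbering. The acyl chain is read as C25 (twenty-three carbons before the carbinol carbon). Glycoside 4 is carried as an anomeric mixture because step 9 destroys that centre.

**Fragment 1**

Step 1
Reactants: 1 D-galactal
Product: 2 6-O-(tert-butyldimethylsilyl)-D-galactal
Conditions: TBSCl, imidazole, DMF, 0 °C
Reagents that add atoms: tert-butyldimethylsilyl chloride, CC(C)(C)[Si](C)(C)Cl
Why: Sterically governed silyl ether formation should take the primary C6 hydroxyl ahead of the two secondary hydroxyls, and no stereocentre is touched.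

Step 2
Reactants: 2 6-O-(tert-butyldimethylsilyl)-D-galactal
Product: 3 6-O-(tert-butyldimethylsilyl)-3,4-O-isopropylidene-D-galactal
Conditions: Me2C(OMe)2, PPTS (cat.), CH2Cl2, rt
Reagents that add atoms: 2,2-dimethoxypropane, COC(C)(C)OC
Why: Acid-catalysed transketalisation closes a cis-fused 1,3-dioxolane on the cis-3,4-diol of the galacto series, and the weak pyridinium acid should leave the enol ether intact.

Step 3
Reactants: 3 6-O-(tert-butyldimethylsilyl)-3,4-O-isopropylidene-D-galactal
Product: 4 N-{[6-O-(tert-butyldimethylsilyl)-2-deoxy-3,4-O-isopropylidene-D-lyxo-hexopyranosyl]oxy}phthalimide (anomeric mixture)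
Conditions: N-hydroxyphthalimide, PPh3·HBr (cat.), THF, rt
Reagents that add atoms: N-hydroxyphthalimide, O=C1c2ccccc2C(=O)N1O
Why: Acid-catalysed addition of a hydroxylic nucleophile to a glycal (2-deoxyglycosylation) protonates C2 and lets the N–OH oxygen capture the oxocarbenium ion, and the new anomeric centre needs no control because step 9 erases it.

**Fragment 2**

Step 4
Reactants: 5 (E)-hept-2-en-1-ol
Product: 6 [(1S,2S)-2-butylcyclopropyl]methanol
Conditions: Et2Zn, CH2I2, DME, (4R,5R)-2-butyl-N,N,N',N'-tetramethyl-1,3,2-dioxaborolane-4,5-dicarboxamide, CH2Cl2, −10 °C to rt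
Reagents that add atoms: diiodomethane, ICI
Why: In the Charette asymmetric Simmons–Smith cyclopropanation the (R,R)-dioxaborolane binds the zinc alkoxide and directs stereospecific syn methylene transfer to one alkene face, so the E geometry becomes the trans ring and the ligand sets both centres as (1S,2S).

Step 5
Reactants: 6 [(1S,2S)-2-butylcyclopropyl]methanol
Product: 7 (1S,2S)-1-(bromomethyl)-2-butylcyclopropane
Conditions: CBr4, PPh3, CH2Cl2, 0 °C
Reagents that add atoms: carbon tetrabromide, BrC(Br)(Br)Br
Why: The Appel reaction replaces the activated oxygen by bromide in an SN2 event at low temperature, which should avoid a cyclopropylcarbinyl cation and leaves both ring stereocentres untouched.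

Step 6
Reactants: 7 (1S,2S)-1-(bromomethyl)-2-butylcyclopropane; 8 (5-chloropent-1-yn-1-yl)trimethylsilane
Product: 10 {6-[(1S,2S)-2-butylcyclopropyl]hex-1-yn-1-yl}trimethylsilane, via 5-(trimethylsilyl)pent-4-yn-1-ylmagnesium chloride 9 (not isolated)
Conditions: 8, Mg, THF, reflux; then 7, Li2CuCl4 (cat.), NMP, THF, 0 °C to rt
Reagents that add atoms: none
Why: The Kochi-type copper-catalysed alkyl–alkyl coupling of a Grignard reagent with a primary bromide is an SN2-like process at copper that should not pass through a free cyclopropylcarbinyl radical, so the ring and its two centres persist.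

Step 7
Reactants: 10 {6-[(1S,2S)-2-butylcyclopropyl]hex-1-yn-1-yl}trimethylsilane
Product: 11 (1S,2S)-1-butyl-2-(hex-5-yn-1-yl)cyclopropane
Conditions: K2CO3 (cat.), MeOH, rt
Reagents that add atoms: none
Why: Base-catalysed methanolytic protodesilylation of an alkynylsilane meets no other reactive group in this hydrocarbon.

Step 8
Reactants: 11 (1S,2S)-1-butyl-2-(hex-5-yn-1-yl)cyclopropane
Product: 13 (1S,2S)-1-[(5E)-6-bromohex-5-en-1-yl]-2-butylcyclopropane, via alkenylzirconocene chloride 12 (not isolated)
Conditions: Cp2Zr(H)Cl, CH2Cl2, rt; then NBS, 0 °C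
Reagents that add atoms: N-bromosuccinimide, O=C1CCC(=O)N1Br
Why: Schwartz hydrozirconation adds Zr–H syn and places the metal on the terminal carbon, and bromodezirconation proceeds with retention, so the E-bromoalkene should result.

**Union of fragments 1 and 2**

Step 9
Reactants: 4 N-{[6-O-(tert-butyldimethylsilyl)-2-deoxy-3,4-O-isopropylidene-D-lyxo-hexopyranosyl]oxy}phthalimide; 13 (1S,2S)-1-[(5E)-6-bromohex-5-en-1-yl]-2-butylcyclopropane
Product: 16 (2R,3R,4R,6E)-11-[(1S,2S)-2-butylcyclopropyl]-1-[(tert-butyldimethylsilyl)oxy]-3,4-(isopropylidenedioxy)undec-6-en-2-yl formate, via anomeric alkoxyl radical 14 (not isolated), via primary C5 radical 15 (not isolated)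
Conditions: NiBr2·dme (10 mol %), 4,4'-di-tert-butyl-2,2'-bipyridine (12 mol %), Ir(ppy)3 (1 mol %), Hantzsch ester, NaHCO3, degassed DMA, blue LEDs, 25 °C
Reagents that add atoms: none
Why: Proposed new method: excited Ir(ppy)3 transfers one electron to the phthalimide of 4, the N–O bond breaks and anomeric alkoxyl radical 14 undergoes β-scission of the C1–C2 bond of the tetrahydropyran ring, paid for by the ester C=O of the O5 formate, to give primary radical 15 at the former 2-deoxy carbon; 15 is captured by the divalent alkenylnickel bromide formed from 13 and zerovalent nickel, reductive elimination from trivalent nickel makes the C5–C6 bond, and the Hantzsch ester returns both catalysts to their resting states. The closest known reaction types are the reductive Suárez-type fragmentation of N-phthalimido glycosides, the nickel/photoredox arylation of β-scission radicals from N-alkoxyphthalimides and the nickel/photoredox alkenylation of alkyl radicals with vinyl halides; only their union on a glycoside is new. No ring is closed: the pyran ring is opened and the dioxolane is untouched. No stereocentre is created: sugar C3, C4 and C5 (chain C4, C3 and C2) never carry spin and are retained, both anomers of 4 converge on one product because C1 becomes the planar formyl carbon, and oxidative addition and reductive elimination keep the E geometry of 13, whose dialkyl alkene lies too high in triplet energy to be isomerised by the sensitiser. The step needs C1–C2 scission to beat C1–O5 or C1–H scission and hydrogen abstraction, which the acetal oxygen O5 secures by making the formate the strongly favoured carbonyl product, and it needs radical capture to beat reduction, which is helped by the unhindered primary radical and by the absence of an oxygen on C2 that would allow oxidation to an oxocarbenium ion. The cyclopropane is safe because no radical is ever generated in fragment 2, and the β-oxygen of 15 is held in the dioxolane and should not be expelled at the radical or trivalent nickel stage.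

Step 10
Reactants: 16 (2R,3R,4R,6E)-11-[(1S,2S)-2-butylcyclopropyl]-1-[(tert-butyldimethylsilyl)oxy]-3,4-(isopropylidenedioxy)undec-6-en-2-yl formate
Product: 17 (2R,3S,4R,6E)-11-[(1S,2S)-2-butylcyclopropyl]-1-[(tert-butyldimethylsilyl)oxy]-3,4-(isopropylidenedioxy)undec-6-en-2-ol
Conditions: K2CO3 (cat.), MeOH, 0 °C
Reagents that add atoms: none
Why: Transesterification of a formate, the most labile of esters, frees only the C2 hydroxyl that the sugar ring oxygen had masked, while silyl ether and acetonide stay in place.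

Step 11
Reactants: 17 (2R,3S,4R,6E)-11-[(1S,2S)-2-butylcyclopropyl]-1-[(tert-butyldimethylsilyl)oxy]-3,4-(isopropylidenedioxy)undec-6-en-2-ol
Product: 19 (2S,3S,4R,6E)-2-azido-11-[(1S,2S)-2-butylcyclopropyl]-1-[(tert-butyldimethylsilyl)oxy]-3,4-(isopropylidenedioxy)undec-6-ene, via C2 triflate 18 (not isolated)
Conditions: Tf2O, pyridine, CH2Cl2, −20 °C; then NaN3, DMF, rt
Reagents that add atoms: sodium azide, [Na+].[N-]=[N+]=[N-]
Why: Sulfonate activation followed by SN2 displacement with azide inverts C2 from R to S and so sets the D-ribo array, a sequence with close precedent on 1-O-protected 3,4-O-isopropylidene lyxo-configured triols.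

Step 12
Reactants: 19 (2S,3S,4R,6E)-2-azido-11-[(1S,2S)-2-butylcyclopropyl]-1-[(tert-butyldimethylsilyl)oxy]-3,4-(isopropylidenedioxy)undec-6-ene
Product: 20 (2S,3S,4R,6E)-11-[(1S,2S)-2-butylcyclopropyl]-1-[(tert-butyldimethylsilyl)oxy]-3,4-(isopropylidenedioxy)undec-6-en-2-amine
Conditions: PPh3, THF/H2O, 50 °C
Reagents that add atoms: none
Why: The Staudinger reduction is chemoselective for the azide and spares the alkene and the cyclopropane that hydrogenation would endanger, with C2 unaffected.

**Fragment 3**

Step 13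
Reactants: 21 1-bromodocosane; 22 methyl (R)-glycidate
Product: 24 methyl (R)-2-hydroxypentacosanoate, via docosylmagnesium bromide 23 (not isolated)
Conditions: 21, Mg, THF, 45 °C; then 22, CuBr·SMe2 (cat.), THF, −40 to −20 °C; 1 M HCl quench
Reagents that add atoms: none
Why: Copper-catalysed SN2 opening of the glycidic ester occurs at its unsubstituted C3, so the stereocentre of 22 is not involved and its R configuration is carried into 24.

Step 14
Reactants: 24 methyl (R)-2-hydroxypentacosanoate
Product: 25 (R)-2-hydroxypentacosanoic acid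
Conditions: LiOH, THF/MeOH/H2O, 40 °C; then 1 M HCl
Reagents that add atoms: lithium hydroxide, [Li+].[OH-]
Why: Mild saponification of a methyl ester should not epimerise the α-hydroxy centre, whose alkoxide disfavours enolisation.

**Endgame**

Step 15
Reactants: 20 (2S,3S,4R,6E)-11-[(1S,2S)-2-butylcyclopropyl]-1-[(tert-butyldimethylsilyl)oxy]-3,4-(isopropylidenedioxy)undec-6-en-2-amine; 25 (R)-2-hydroxypentacosanoic acid
Product: 26 (2R)-N-{(2S,3S,4R,6E)-11-[(1S,2S)-2-butylcyclopropyl]-1-[(tert-butyldimethylsilyl)oxy]-3,4-(isopropylidenedioxy)undec-6-en-2-yl}-2-hydroxypentacosanamide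
Conditions: EDC, HOBt, CH2Cl2/THF, rt
Reagents that add atoms: none
Why: In this carbodiimide/HOBt amide coupling the primary amine outcompetes the hindered secondary α-hydroxyl, so the acid needs no protection and HOBt suppresses epimerisation.

Step 16
Reactants: 26 (2R)-N-{(2S,3S,4R,6E)-11-[(1S,2S)-2-butylcyclopropyl]-1-[(tert-butyldimethylsilyl)oxy]-3,4-(isopropylidenedioxy)undec-6-en-2-yl}-2-hydroxypentacosanamide
Product: 27 (2R)-N-{(2S,3S,4R,6E)-11-[(1S,2S)-2-butylcyclopropyl]-1,3,4-trihydroxyundec-6-en-2-yl}-2-hydroxypentacosanamide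
Conditions: 1 M aq HCl, THF, 40 °C
Reagents that add atoms: none
Why: Acid hydrolysis removes the acetonide and the primary silyl ether in one operation, while the isolated E-alkene, the dialkylcyclopropane and the amide are inert to dilute acid.

**Compound list**
1 | D-galactal | OC[C@H]1OC=C[C@@H](O)[C@H]1O | starting material
2 | 6-O-(tert-butyldimethylsilyl)-D-galactal | CC(C)(C)[Si](C)(C)OC[C@H]1OC=C[C@@H](O)[C@H]1O | intermediate
3 | 6-O-(tert-butyldimethylsilyl)-3,4-O-isopropylidene-D-galactal | CC(C)(C)[Si](C)(C)OC[C@H]1OC=C[C@H]2OC(C)(C)O[C@@H]12 | intermediate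
4 | N-{[6-O-(tert-butyldimethylsilyl)-2-deoxy-3,4-O-isopropylidene-D-lyxo-hexopyranosyl]oxy}phthalimide, anomeric mixture | CC(C)(C)[Si](C)(C)OC[C@H]1OC(ON3C(=O)c4ccccc4C3=O)C[C@H]2OC(C)(C)O[C@@H]12 | intermediate
5 | (E)-hept-2-en-1-ol | CCCC/C=C/CO | starting material
6 | [(1S,2S)-2-butylcyclopropyl]methanol | OC[C@H]1C[C@@H]1CCCC | intermediate
7 | (1S,2S)-1-(bromomethyl)-2-butylcyclopropane | BrC[C@H]1C[C@@H]1CCCC | intermediate
8 | (5-chloropent-1-yn-1-yl)trimethylsilane | C[Si](C)(C)C#CCCCCl | starting material
9 | 5-(trimethylsilyl)pent-4-yn-1-ylmagnesium chloride | C[Si](C)(C)C#CCCC[Mg]Cl | intermediate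
10 | {6-[(1S,2S)-2-butylcyclopropyl]hex-1-yn-1-yl}trimethylsilane | C[Si](C)(C)C#CCCCC[C@H]1C[C@@H]1CCCC | intermediate
11 | (1S,2S)-1-butyl-2-(hex-5-yn-1-yl)cyclopropane | C#CCCCC[C@H]1C[C@@H]1CCCC | intermediate
12 | chloro{(1E)-6-[(1S,2S)-2-butylcyclopropyl]hex-1-en-1-yl}zirconocene (cyclopentadienyl rings drawn σ-bonded) | Cl[Zr](C1C=CC=C1)(C2C=CC=C2)/C=C/CCCC[C@H]3C[C@@H]3CCCC | intermediate
13 | (1S,2S)-1-[(5E)-6-bromohex-5-en-1-yl]-2-butylcyclopropane | Br/C=C/CCCC[C@H]1C[C@@H]1CCCC | intermediate
14 | 6-O-(tert-butyldimethylsilyl)-2-deoxy-3,4-O-isopropylidene-D-lyxo-hexopyranos-1-yloxyl radical | CC(C)(C)[Si](C)(C)OC[C@H]1OC([O])C[C@H]2OC(C)(C)O[C@@H]12 | intermediate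
15 | primary C5 radical: the 2-formyloxy-1-silyloxy-3,4-(isopropylidenedioxy)pent-5-yl radical | O=CO[C@H](CO[Si](C)(C)C(C)(C)C)[C@@H]1OC(C)(C)O[C@@H]1[CH2] | intermediate
16 | (2R,3R,4R,6E)-11-[(1S,2S)-2-butylcyclopropyl]-1-[(tert-butyldimethylsilyl)oxy]-3,4-(isopropylidenedioxy)undec-6-en-2-yl formate | O=CO[C@H](CO[Si](C)(C)C(C)(C)C)[C@@H]1OC(C)(C)O[C@@H]1C/C=C/CCCC[C@H]2C[C@@H]2CCCC | intermediate
17 | (2R,3S,4R,6E)-11-[(1S,2S)-2-butylcyclopropyl]-1-[(tert-butyldimethylsilyl)oxy]-3,4-(isopropylidenedioxy)undec-6-en-2-ol | O[C@H](CO[Si](C)(C)C(C)(C)C)[C@@H]1OC(C)(C)O[C@@H]1C/C=C/CCCC[C@H]2C[C@@H]2CCCC | intermediate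
18 | C2 trifluoromethanesulfonate of 17, configuration unchanged | FC(F)(F)S(=O)(=O)O[C@H](CO[Si](C)(C)C(C)(C)C)[C@@H]1OC(C)(C)O[C@@H]1C/C=C/CCCC[C@H]2C[C@@H]2CCCC | intermediate
19 | (2S,3S,4R,6E)-2-azido-11-[(1S,2S)-2-butylcyclopropyl]-1-[(tert-butyldimethylsilyl)oxy]-3,4-(isopropylidenedioxy)undec-6-ene | [N-]=[N+]=N[C@@H](CO[Si](C)(C)C(C)(C)C)[C@@H]1OC(C)(C)O[C@@H]1C/C=C/CCCC[C@H]2C[C@@H]2CCCC | intermediate
20 | (2S,3S,4R,6E)-11-[(1S,2S)-2-butylcyclopropyl]-1-[(tert-butyldimethylsilyl)oxy]-3,4-(isopropylidenedioxy)undec-6-en-2-amine | N[C@@H](CO[Si](C)(C)C(C)(C)C)[C@@H]1OC(C)(C)O[C@@H]1C/C=C/CCCC[C@H]2C[C@@H]2CCCC | intermediate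
21 | 1-bromodocosane | CCCCCCCCCCCCCCCCCCCCCCBr | starting material
22 | methyl (R)-glycidate (methyl (2R)-oxirane-2-carboxylate) | COC(=O)[C@H]1CO1 | starting material
23 | docosylmagnesium bromide | CCCCCCCCCCCCCCCCCCCCCC[Mg]Br | intermediate
24 | methyl (R)-2-hydroxypentacosanoate | CCCCCCCCCCCCCCCCCCCCCCC[C@@H](O)C(=O)OC | intermediate
25 | (R)-2-hydroxypentacosanoic acid | CCCCCCCCCCCCCCCCCCCCCCC[C@@H](O)C(=O)O | intermediate
26 | (2R)-N-{(2S,3S,4R,6E)-11-[(1S,2S)-2-butylcyclopropyl]-1-[(tert-butyldimethylsilyl)oxy]-3,4-(isopropylidenedioxy)undec-6-en-2-yl}-2-hydroxypentacosanamide | CCCCCCCCCCCCCCCCCCCCCCC[C@@H](O)C(=O)N[C@@H](CO[Si](C)(C)C(C)(C)C)[C@@H]1OC(C)(C)O[C@@H]1C/C=C/CCCC[C@H]2C[C@@H]2CCCC | intermediate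
27 | (2R)-N-{(2S,3S,4R,6E)-11-[(1S,2S)-2-butylcyclopropyl]-1,3,4-trihydroxyundec-6-en-2-yl}-2-hydroxypentacosanamide | CCCCCCCCCCCCCCCCCCCCCCC[C@@H](O)C(=O)N[C@@H](CO)[C@H](O)[C@H](O)C/C=C/CCCC[C@H]1C[C@@H]1CCCC | target

**Step count**
- Total step count: 16.
- Longest linear sequence: 11 steps, from 5 through steps 4–8, 9–12, 15 and 16.

**Steps most likely to fail**

1. Step 9 (Proposed new method).
   - What may go wrong: hydrogen-atom transfer from the Hantzsch ester to 14 or 15 may outrun scission or nickel capture. Hydrodehalogenation or dimerisation of 13 may also drain the nickel cycle.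
   - Fallback: known chemistry makes the same bond in separate stages and sets out from glycal 3. PPh3·HBr-catalysed hydration in wet THF gives the lactol 6-O-(tert-butyldimethylsilyl)-2-deoxy-3,4-O-isopropylidene-D-lyxo-hexopyranose F1. The oxidative Suárez fragmentation (PhI(OAc)2, I2, CH2Cl2, visible light) cleaves the same C1–C2 bond and traps the radical as the primary iodide 5-O-(tert-butyldimethylsilyl)-1-deoxy-4-O-formyl-1-iodo-2,3-O-isopropylidene-D-lyxitol F2. Nickel-catalysed reductive cross-electrophile coupling of F2 with 13 (NiBr2·dme, 2,2'-bipyridine, Mn, DMA) comes back to the route at formate 16.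

2. Step 6.
   - What may go wrong: single-electron transfer to bromide 7, or its ionisation, would open the cyclopropylcarbinyl unit to a homoallyl chain and erase both ring stereocentres. Sluggish magnesium insertion into chloride 8 may favour Wurtz-type dimerisation.
   - Fallback: it sets out from alcohol 6 and never makes the carbon next to the ring an electrophile or a radical. Swern oxidation gives (1S,2S)-2-butylcyclopropane-1-carbaldehyde F3. Wittig methylenation with Ph3P=CH2 gives (1S,2R)-1-butyl-2-ethenylcyclopropane F4. Concerted hydroboration with 9-BBN-H gives 9-{2-[(1S,2S)-2-butylcyclopropyl]ethyl}-9-borabicyclo[3.3.1]nonane F5. Alkyl–alkyl Suzuki–Miyaura coupling with commercial (4-bromobut-1-yn-1-yl)trimethylsilane (Pd(OAc)2, PCy3, K3PO4·H2O, THF, rt) comes back at silylalkyne 10.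

3. Step 13.
   - What may go wrong: addition of the Grignard reagent to the ester carbonyl may compete with epoxide opening. The C22 organometallic may also precipitate at the low temperature that regiocontrol requires.
   - Fallback: it sets out from bromide 21 through Grignard reagent 23 and uses an electrophile without a carbonyl group. CuI-catalysed opening of commercial (S)-glycidol at 0 °C, with one extra equivalent of 23 for the hydroxyl, gives (R)-pentacosane-1,2-diol F6. Chemoselective nitroxyl-catalysed oxidation of the primary alcohol (TEMPO, NaOCl cat., NaClO2, buffered MeCN/toluene) comes back at acid 25 and bypasses ester 24.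

**Further compounds**
F1 | step 9 | 6-O-(tert-butyldimethylsilyl)-2-deoxy-3,4-O-isopropylidene-D-lyxo-hexopyranose | CC(C)(C)[Si](C)(C)OC[C@H]1OC(O)C[C@H]2OC(C)(C)O[C@@H]12
F2 | step 9 | 5-O-(tert-butyldimethylsilyl)-1-deoxy-4-O-formyl-1-iodo-2,3-O-isopropylidene-D-lyxitol | O=CO[C@H](CO[Si](C)(C)C(C)(C)C)[C@@H]1OC(C)(C)O[C@@H]1CI
F3 | step 6 | (1S,2S)-2-butylcyclopropane-1-carbaldehyde | O=C[C@H]1C[C@@H]1CCCC
F4 | step 6 | (1S,2R)-1-butyl-2-ethenylcyclopropane | C=C[C@H]1C[C@@H]1CCCC
F5 | step 6 | 9-{2-[(1S,2S)-2-butylcyclopropyl]ethyl}-9-borabicyclo[3.3.1]nonane | C1CC2CCCC(C1)B2CC[C@H]3C[C@@H]3CCCC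
F6 | step 13 | (R)-pentacosane-1,2-diol | CCCCCCCCCCCCCCCCCCCCCCC[C@@H](O)CO
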